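**Strategy.** Ring B of the target holds a C6 ketone and a C8(17) exocyclic methylene on the two sides of the C5–C10–C9 chain. That makes it a δ,ε-unsaturated carbonyl compound, the retron of an oxy-Cope rearrangement. Everything rests on forming C9–C10 by an anionic oxy-Cope rearrangement of a C6 carbinol that carries the chlorinated cyclohexene ring A (from actinol) and an (E)-2-methylalk-2-enyl chain. In one operation this sets quaternary C10, C9 and, on protonation, C5, and unveils a C6 aldehyde and a C9 isopropenyl group, which a type II carbonyl-ene reaction joins into ring B. The precursor is a monocyclic dienol assembled from an enal and an allyl chloride.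

Key step: step 10

Remark: labdane numbering of the target is used for all atoms (C1–C10 decalin, C11–C12 chain, C13–C16 imide, C17 exocyclic CH2, C20 angular CH3), and compounds 1, 8, 9, 21 and 22 are taken as purchased.

**Step 1**
Reactants: 1 (4R,6R)-actinol
Product: 2 (1S,5R)-3,3,5-trimethyl-4-oxocyclohexyl benzoate
Conditions: PPh3, DIAD, BzOH, THF, 0 °C to rt
Reagents that add atoms: benzoic acid, OC(=O)c1ccccc1
Why: Mitsunobu esterification should invert the carbinol carbon (future C2) by SN2 attack of benzoate on the alkoxyphosphonium ion, the first of two inversions that together retain the actinol configuration for the chloride.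

**Step 2**
Reactants: 2 (1S,5R)-3,3,5-trimethyl-4-oxocyclohexyl benzoate
Product: 4 (S)-3,5,5-trimethyl-4-{[(trifluoromethyl)sulfonyl]oxy}cyclohex-3-en-1-yl benzoate, via potassium enolate 3 (not isolated)
Conditions: KHMDS, THF, −78 °C; PhNTf2, −78 to 0 °C
Reagents that add atoms: N-phenylbis(trifluoromethanesulfonimide), O=S(=O)(N(c1ccccc1)S(=O)(=O)C(F)(F)F)C(F)(F)F
Why: Only the methyl-bearing α-carbon has a hydrogen, so enolisation and O-triflation should give the single tetrasubstituted enol triflate (the methyl stereocentre is erased, the benzoate has no α-hydrogen).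

**Step 3**
Reactants: 4 (S)-3,5,5-trimethyl-4-{[(trifluoromethyl)sulfonyl]oxy}cyclohex-3-en-1-yl benzoate
Product: 5 (S)-4-hydroxy-2,6,6-trimethylcyclohex-1-en-1-yl trifluoromethanesulfonate
Conditions: K2CO3 (cat.), MeOH, 0 °C to rt
Reagents that add atoms: none
Why: Zemplén-type transesterification should free the alcohol while the hindered enol triflate survives, and it is done before the enal exists because a δ-acyloxy enal would eliminate under base.

**Step 4**
Reactants: 5 (S)-4-hydroxy-2,6,6-trimethylcyclohex-1-en-1-yl trifluoromethanesulfonate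
Product: 6 (R)-4-chloro-2,6,6-trimethylcyclohex-1-en-1-yl trifluoromethanesulfonate
Conditions: PPh3, CCl4, MeCN, 60 °C
Reagents that add atoms: carbon tetrachloride, ClC(Cl)(Cl)Cl
Why: The Appel reaction should give the chloride with clean SN2 inversion (second inversion, future 2α-Cl), the electron-poor enol triflate alkene offering no homoallylic participation.

**Step 5**
Reactants: 6 (R)-4-chloro-2,6,6-trimethylcyclohex-1-en-1-yl trifluoromethanesulfonate
Product: 7 (R)-4-chloro-2,6,6-trimethylcyclohex-1-ene-1-carbaldehyde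
Conditions: Pd(PPh3)4 (5 mol %), CO (1 atm), Bu3SnH (slow addition), THF, 50 °C
Reagents that add atoms: carbon monoxide, [C-]#[O+]
Why: Stille-type reductive carbonylation (oxidative addition, CO insertion, Sn–H transmetalation, reductive elimination) should install C6 as the enal under neutral conditions that leave the secondary chloride and the base-labile δ-chloro enal untouched.

**Step 6**
Reactants: 8 3-[(tert-butyldimethylsilyl)oxy]propanal; 9 ethyl 2-(triphenyl-λ5-phosphanylidene)propanoate
Product: 10 ethyl (E)-5-[(tert-butyldimethylsilyl)oxy]-2-methylpent-2-enoate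
Conditions: CH2Cl2, rt
Reagents that add atoms: none
Why: Wittig olefination with the stabilised α-methyl ylide should give the (E)-trisubstituted enoate (future C8=C9) under thermodynamic control of oxaphosphetane formation.

**Step 7**
Reactants: 10 ethyl (E)-5-[(tert-butyldimethylsilyl)oxy]-2-methylpent-2-enoate
Product: 11 (E)-5-[(tert-butyldimethylsilyl)oxy]-2-methylpent-2-en-1-ol
Conditions: DIBAL-H, CH2Cl2, −78 °C; Rochelle salt
Reagents that add atoms: none
Why: 1,2-Reduction of the enoate by DIBAL-H should give the allylic alcohol without touching the alkene geometry or the silyl ether.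

**Step 8**
Reactants: 11 (E)-5-[(tert-butyldimethylsilyl)oxy]-2-methylpent-2-en-1-ol
Product: 12 tert-butyl{[(E)-5-chloro-4-methylpent-3-en-1-yl]oxy}dimethylsilane
Conditions: PPh3, CCl4, CH2Cl2, 0 °C to rt
Reagents that add atoms: carbon tetrachloride, ClC(Cl)(Cl)Cl
Why: Appel chlorination of a primary allylic alcohol should proceed by direct SN2 without allylic transposition or E/Z scrambling.

**Step 9**
Reactants: 7 (R)-4-chloro-2,6,6-trimethylcyclohex-1-ene-1-carbaldehyde; 12 tert-butyl{[(E)-5-chloro-4-methylpent-3-en-1-yl]oxy}dimethylsilane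
Product: 14 (E)-6-[(tert-butyldimethylsilyl)oxy]-1-[(4R)-4-chloro-2,6,6-trimethylcyclohex-1-en-1-yl]-3-methylhex-3-en-1-ol (both C6 carbinol epimers), via allylbarium chloride 13 (not isolated)
Conditions: BaI2, lithium biphenylide (2 equiv), THF, rt; 12, −78 °C; then 7, −78 °C; aq NH4Cl
Reagents that add atoms: none
Why: Allylbarium reagents made at −78 °C keep their (E)-geometry and add to aldehydes at the unsubstituted α-carbon (1,2-addition), which should give the linear 1,5-dien-3-ol; the new carbinol centre is not controlled and need not be.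

**Step 10**
Reactants: 14 (E)-6-[(tert-butyldimethylsilyl)oxy]-1-[(4R)-4-chloro-2,6,6-trimethylcyclohex-1-en-1-yl]-3-methylhex-3-en-1-ol
Product: 17 (1S,2R,4S)-2-[(3S)-5-{[tert-butyl(dimethyl)silyl]oxy}-2-methylpent-1-en-3-yl]-4-chloro-2,6,6-trimethylcyclohexane-1-carbaldehyde, via potassium alkoxide 15 (not isolated), via potassium enolate 16 (not isolated)
Conditions: KHMDS, 18-crown-6, THF, −78 to 0 °C (rt if needed); AcOH, −78 °C
Reagents that add atoms: none
Why: Deprotonation gives alkoxide 15, whose oxyanion weakens the C6–C17 σ-bond so that a concerted [3,3]-shift through the chair array C10=C5–C6(O–)–C17–C8=C9 forms C9–C10 and enolate 16; the closest known reaction type is the anionic (Evans–Golob) oxy-Cope rearrangement of 1,5-dien-3-ols. No ring is closed here: the step makes the one bond ring B lacks and unveils the aldehyde/isopropenyl pair that closes it in step 11. C10 is controlled by ring A: the C4 gem-dimethyl group makes a pseudoaxial chlorine suffer a syn-axial Me/Cl clash, so the half-chair with equatorial Cl dominates and the sigmatropic array must lie over the face anti to the pseudoaxial C4 methyl, which places C9 cis to Cl and the C10 methyl trans to it. C9 is controlled by the (E)-C8=C9 geometry in the chair (C11 pseudo-equatorial, H9 anti to the C10 methyl), and C5 by axial protonation of 16 from the face opposite the two syn-axial methyls on C4 and C10, which gives the 5α-H aldehyde. The step needs the [3,3] path to beat retro-allylation/[1,3] recombination and E2 loss of HCl; low temperature and the unactivated secondary chloride should secure this, and both carbinol epimers of 14 should converge because that centre becomes sp2.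

**Step 11**
Reactants: 17 (1S,2R,4S)-2-[(3S)-5-{[tert-butyl(dimethyl)silyl]oxy}-2-methylpent-1-en-3-yl]-4-chloro-2,6,6-trimethylcyclohexane-1-carbaldehyde
Product: 18 12-[(tert-butyldimethylsilyl)oxy]-2α-chloro-13,14,15,16-tetranorlabd-8(17)-en-6ξ-ol
Conditions: Me2AlCl, CH2Cl2, −78 to 0 °C
Reagents that add atoms: none
Why: A type II intramolecular carbonyl-ene reaction (Snider conditions) should bond C6 to the isopropenyl CH2 (which becomes C7) while the former methyl becomes the C17 exocyclic methylene, closing ring B through a chair that gives the trans-decalin; the C6 carbinol configuration is inconsequential.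

**Step 12**
Reactants: 18 12-[(tert-butyldimethylsilyl)oxy]-2α-chloro-13,14,15,16-tetranorlabd-8(17)-en-6ξ-ol
Product: 19 2α-chloro-13,14,15,16-tetranorlabd-8(17)-ene-6ξ,12-diol
Conditions: HF·pyridine, THF/pyridine, 0 °C to rt
Reagents that add atoms: none
Why: Fluoride cleavage of the primary TBS ether should free C12–OH before any base-sensitive β,γ-enone is present.

**Step 13**
Reactants: 19 2α-chloro-13,14,15,16-tetranorlabd-8(17)-ene-6ξ,12-diol
Product: 20 2α-chloro-6-oxo-13,14,15,16-tetranorlabd-8(17)-en-12-al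
Conditions: Dess–Martin periodinane (2.5 equiv), pyridine, CH2Cl2, 0 °C to rt
Reagents that add atoms: none
Why: Buffered Dess–Martin oxidation should convert both alcohols at once, giving the C6 ketone as the unconjugated β,γ-enone and the C12 aldehyde without touching C5.

**Step 14**
Reactants: 21 (R)-4-benzyl-1,3-oxazolidin-2-one; 22 3-cyanopropanoic acid
Product: 24 4-[(4R)-4-benzyl-2-oxo-1,3-oxazolidin-3-yl]-4-oxobutanenitrile, via mixed pivalic anhydride 23 (not isolated)
Conditions: PivCl, Et3N, THF, −20 °C; then 21, LiCl, rt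
Reagents that add atoms: none
Why: N-acylation of the oxazolidinone by the mixed anhydride (LiCl/Et3N method) should give the imide, whose nitrile is a masked primary amide that cannot attack the activated acyl group prematurely.

**Step 15**
Reactants: 20 2α-chloro-6-oxo-13,14,15,16-tetranorlabd-8(17)-en-12-al; 24 4-[(4R)-4-benzyl-2-oxo-1,3-oxazolidin-3-yl]-4-oxobutanenitrile
Product: 26 (4R)-4-benzyl-3-[(12S,13R)-2α-chloro-15-cyano-12-hydroxy-6-oxo-... acyl]oxazolidin-2-one, i.e. the syn-aldol adduct with C16 as the N-acyl carbonyl and C15 as nitrile, via (Z)-dibutylboron enolate 25 (not isolated)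
Conditions: Bu2BOTf (1.1 equiv), i-Pr2NEt, 24 (1.2 equiv), CH2Cl2, −78 to 0 °C; 20, −78 to 0 °C; pH 7 buffer, MeOH, H2O2, 0 °C
Reagents that add atoms: none
Why: The Evans boron aldol reaction via the (Z)-enolate and a Zimmerman–Traxler chair should give the syn adduct with (12S,13R) configuration under control of the (R)-auxiliary, the aldehyde reacting far faster than the hindered C6 ketone when no free Bu2BOTf remains.

**Step 16**
Reactants: 26 syn-aldol adduct
Product: 28 haterumaimide G, via primary amide 27 (not isolated)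
Conditions: [PtH{(PMe2O)2H}(PMe2OH)] (5 mol %), EtOH/H2O, 80 °C; then i-Pr2NEt (cat.), CH2Cl2, rt
Reagents that add atoms: water, O
Why: Neutral Ghaffar–Parkins hydration should turn the nitrile into the C15 amide, whose nitrogen then attacks the activated C16 N-acyl carbonyl (5-exo-trig) and expels the oxazolidinone to close the succinimide without base-induced conjugation of the β,γ-enone.

**Compound list**

1 | (4R,6R)-4-hydroxy-2,2,6-trimethylcyclohexan-1-one (actinol) | O=C1C(C)(C)C[C@H](O)C[C@H]1C | starting material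
2 | (1S,5R)-3,3,5-trimethyl-4-oxocyclohexyl benzoate | O=C1C(C)(C)C[C@@H](OC(=O)c2ccccc2)C[C@H]1C | intermediate
3 | potassium (S)-4-(benzoyloxy)-2,6,6-trimethylcyclohex-1-en-1-olate | [K+].[O-]C1=C(C)C[C@H](OC(=O)c2ccccc2)CC1(C)C | intermediate
4 | (S)-3,5,5-trimethyl-4-{[(trifluoromethyl)sulfonyl]oxy}cyclohex-3-en-1-yl benzoate | CC1=C(OS(=O)(=O)C(F)(F)F)C(C)(C)C[C@@H](OC(=O)c2ccccc2)C1 | intermediate
5 | (S)-4-hydroxy-2,6,6-trimethylcyclohex-1-en-1-yl trifluoromethanesulfonate | CC1=C(OS(=O)(=O)C(F)(F)F)C(C)(C)C[C@@H](O)C1 | intermediate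
6 | (R)-4-chloro-2,6,6-trimethylcyclohex-1-en-1-yl trifluoromethanesulfonate | CC1=C(OS(=O)(=O)C(F)(F)F)C(C)(C)C[C@H](Cl)C1 | intermediate
7 | (R)-4-chloro-2,6,6-trimethylcyclohex-1-ene-1-carbaldehyde | O=CC1=C(C)C[C@@H](Cl)CC1(C)C | intermediate
8 | 3-[(tert-butyldimethylsilyl)oxy]propanal | O=CCCO[Si](C)(C)C(C)(C)C | starting material
9 | ethyl 2-(triphenyl-λ5-phosphanylidene)propanoate | CCOC(=O)C(C)=P(c1ccccc1)(c1ccccc1)c1ccccc1 | starting material
10 | ethyl (E)-5-[(tert-butyldimethylsilyl)oxy]-2-methylpent-2-enoate | CCOC(=O)/C(C)=C/CCO[Si](C)(C)C(C)(C)C | intermediate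
11 | (E)-5-[(tert-butyldimethylsilyl)oxy]-2-methylpent-2-en-1-ol | OC/C(C)=C/CCO[Si](C)(C)C(C)(C)C | intermediate
12 | tert-butyl{[(E)-5-chloro-4-methylpent-3-en-1-yl]oxy}dimethylsilane | ClC/C(C)=C/CCO[Si](C)(C)C(C)(C)C | intermediate
13 | {(E)-5-[(tert-butyldimethylsilyl)oxy]-2-methylpent-2-en-1-yl}barium chloride | Cl[Ba]C/C(C)=C/CCO[Si](C)(C)C(C)(C)C | intermediate
14 | (E)-6-[(tert-butyldimethylsilyl)oxy]-1-[(4R)-4-chloro-2,6,6-trimethylcyclohex-1-en-1-yl]-3-methylhex-3-en-1-ol, both carbinol epimers | CC1=C(C(O)C/C(C)=C/CCO[Si](C)(C)C(C)(C)C)C(C)(C)C[C@H](Cl)C1 | intermediate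
15 | potassium alkoxide of 14 | [K+].CC1=C(C([O-])C/C(C)=C/CCO[Si](C)(C)C(C)(C)C)C(C)(C)C[C@H](Cl)C1 | intermediate
16 | potassium enolate of 17 (C5=C6 enolate; 2α-Cl, 10β-CH3, 9α-H) | [K+].[O-]C=C1C(C)(C)C[C@H](Cl)C[C@]1(C)[C@@H](CCO[Si](C)(C)C(C)(C)C)C(C)=C | intermediate
17 | (1S,2R,4S)-2-[(3S)-5-{[tert-butyl(dimethyl)silyl]oxy}-2-methylpent-1-en-3-yl]-4-chloro-2,6,6-trimethylcyclohexane-1-carbaldehyde | O=C[C@H]1C(C)(C)C[C@H](Cl)C[C@]1(C)[C@@H](CCO[Si](C)(C)C(C)(C)C)C(C)=C | intermediate
18 | 12-[(tert-butyldimethylsilyl)oxy]-2α-chloro-13,14,15,16-tetranorlabd-8(17)-en-6ξ-ol (5α-H, 9α-H, 10β-CH3) | C=C1CC(O)[C@H]2C(C)(C)C[C@H](Cl)C[C@]2(C)[C@H]1CCO[Si](C)(C)C(C)(C)C | intermediate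
19 | 2α-chloro-13,14,15,16-tetranorlabd-8(17)-ene-6ξ,12-diol | C=C1CC(O)[C@H]2C(C)(C)C[C@H](Cl)C[C@]2(C)[C@H]1CCO | intermediate
20 | 2α-chloro-6-oxo-13,14,15,16-tetranorlabd-8(17)-en-12-al | C=C1CC(=O)[C@H]2C(C)(C)C[C@H](Cl)C[C@]2(C)[C@H]1CC=O | intermediate
21 | (R)-4-benzyl-1,3-oxazolidin-2-one | O=C1N[C@H](Cc2ccccc2)CO1 | starting material
22 | 3-cyanopropanoic acid | N#CCCC(=O)O | starting material
23 | 3-cyanopropanoic pivalic anhydride | N#CCCC(=O)OC(=O)C(C)(C)C | intermediate
24 | 4-[(4R)-4-benzyl-2-oxo-1,3-oxazolidin-3-yl]-4-oxobutanenitrile | N#CCCC(=O)N1[C@H](Cc2ccccc2)COC1=O | intermediate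
25 | (Z)-dibutylboron enolate of 24 | CCCCB(CCCC)O/C(=C\CC#N)N1[C@H](Cc2ccccc2)COC1=O | intermediate
26 | (12S,13R) syn-aldol adduct: 2α-chloro-12-hydroxy-6-oxolabd-8(17)-ene with C15 as nitrile and C16 as N-acyl-(R)-4-benzyloxazolidinone | C=C1CC(=O)[C@H]2C(C)(C)C[C@H](Cl)C[C@]2(C)[C@H]1C[C@H](O)[C@@H](CC#N)C(=O)N1[C@H](Cc2ccccc2)COC1=O | intermediate
27 | (12S,13R) primary amide: as 26 with C15 as CONH2 | C=C1CC(=O)[C@H]2C(C)(C)C[C@H](Cl)C[C@]2(C)[C@H]1C[C@H](O)[C@@H](CC(N)=O)C(=O)N1[C@H](Cc2ccccc2)COC1=O | intermediate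
28 | haterumaimide G, (3R)-3-[(1S)-1-hydroxy-2-(2α-chloro-6-oxo-decalinyl)ethyl]pyrrolidine-2,5-dione | C=C1CC(=O)[C@H]2C(C)(C)C[C@H](Cl)C[C@]2(C)[C@H]1C[C@H](O)[C@H]1CC(=O)NC1=O | target

**Total step count:** 16
**Longest linear sequence:** 12 steps (steps 1–5, 9–13, 15, 16)

**Steps most likely to fail**

Step 10 (key step). The two carbinol epimers of 15 may not share one transition-state face, so that one of them rearranges across the ring-A face syn to the pseudoaxial C4 methyl and gives the C10 epimer. Ion-pair dissociation may also divert material into retro-allylation or a formal [1,3] shift. The fallback replaces conformational control alone by chirality transfer from a defined carbinol. It sets out from 14, which is oxidised (Dess–Martin periodinane, pyridine, CH2Cl2, 0 °C) to the β,γ-unsaturated ketone (E)-6-[(tert-butyldimethylsilyl)oxy]-1-[(4R)-4-chloro-2,6,6-trimethylcyclohex-1-en-1-yl]-3-methylhex-3-en-1-one F1. F1 is reduced at once with the (R)-Me-CBS oxazaborolidine and catecholborane (toluene, −78 °C) to the single (1S)-carbinol F2. In F2 the oxyanion sits pseudo-equatorial in the same chair that the ring already prefers, so both control elements point the same way. F2 is then rearranged under the conditions of step 10 and comes back to the route at 17.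

Step 9. The barium insertion or the addition may lose α-regioselectivity or (E)-geometry (branched γ-adduct, Z-isomer), 12 may undergo Wurtz coupling, or the basic reagent may deprotonate 7 at C1 with vinylogous loss of chloride. The fallback uses an acid-catalysed allyl transfer and no basic organometallic. It sets out from 12, which is added to acetone under zinc Barbier conditions (Zn, THF/aq NH4Cl), where γ-attack is the normal course, to give 3-{2-[(tert-butyldimethylsilyl)oxy]ethyl}-2,4-dimethylpent-4-en-2-ol F3. F3 then hands its allyl group to 7 under Sn(OTf)2 catalysis (CH2Cl2, rt) by hemiacetal formation, ionisation and 2-oxonia-Cope rearrangement through a chair with the CH2CH2OTBS group equatorial. This should release acetone and give the linear (E)-homoallylic alcohol, coming back to the route at 14.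

Step 16. The C12 hydroxyl may add to the metal-bound nitrile (imidate or lactone formation), or the N-acyl oxazolidinone may solvolyse before the amide nitrogen closes the ring. The fallback builds the imide through a lactone and ammonia. It sets out from 20 and 21: 21 is acylated with methyl 4-chloro-4-oxobutanoate (n-BuLi, THF, −78 °C) to methyl 4-[(4R)-4-benzyl-2-oxo-1,3-oxazolidin-3-yl]-4-oxobutanoate F4. The dibutylboron enolate of F4 adds to 20 with the same Evans syn selectivity, and the adduct lactonises (C12–O onto the methyl ester, PPTS if needed) to the (12S,13R) 15,12-γ-lactone N-acyl oxazolidinone F5. Ammonia (THF/MeOH, 0 °C) displaces the auxiliary to give the (12S,13R) 15,12-γ-lactone 16-carboxamide F6. A catalytic amine base then promotes attack of the amide nitrogen on the lactone carbonyl C15, which opens the lactone, frees C12–OH and closes the succinimide, coming back to the route at 28.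

**Further compounds**

F1 | step 10 | (E)-6-[(tert-butyldimethylsilyl)oxy]-1-[(4R)-4-chloro-2,6,6-trimethylcyclohex-1-en-1-yl]-3-methylhex-3-en-1-one | CC1=C(C(=O)C/C(C)=C/CCO[Si](C)(C)C(C)(C)C)C(C)(C)C[C@H](Cl)C1
F2 | step 10 | (1S,E)-6-[(tert-butyldimethylsilyl)oxy]-1-[(4R)-4-chloro-2,6,6-trimethylcyclohex-1-en-1-yl]-3-methylhex-3-en-1-ol | CC1=C([C@@H](O)C/C(C)=C/CCO[Si](C)(C)C(C)(C)C)C(C)(C)C[C@H](Cl)C1
F3 | step 9 | 3-{2-[(tert-butyldimethylsilyl)oxy]ethyl}-2,4-dimethylpent-4-en-2-ol (racemic) | CC(=C)C(CCO[Si](C)(C)C(C)(C)C)C(C)(C)O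
F4 | step 16 | methyl 4-[(4R)-4-benzyl-2-oxo-1,3-oxazolidin-3-yl]-4-oxobutanoate | COC(=O)CCC(=O)N1[C@H](Cc2ccccc2)COC1=O
F5 | step 16 | (12S,13R)-2α-chloro-6-oxolabd-8(17)-en-15,12-olide with C16 as N-acyl-(R)-4-benzyloxazolidinone | C=C1CC(=O)[C@H]2C(C)(C)C[C@H](Cl)C[C@]2(C)[C@H]1C[C@@H]1OC(=O)C[C@H]1C(=O)N1[C@H](Cc2ccccc2)COC1=O
F6 | step 16 | (12S,13R)-2α-chloro-6-oxolabd-8(17)-en-15,12-olide-16-carboxamide | C=C1CC(=O)[C@H]2C(C)(C)C[C@H](Cl)C[C@]2(C)[C@H]1C[C@@H]1OC(=O)C[C@H]1C(N)=O
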